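The constants used here were chosen freely; what happens was integrated by code.

At early times each by-product that forms meets starting material that can bind it, and the by-product-assisted route needs it free.

    starting material + by-product ⇌ idle adduct, settled at all times (K1 = 350 M⁻¹)
    starting material + reagent → target + by-product (k2 = 0.0052 M⁻¹ s⁻¹)
    starting material + reagent + by-product → target + 2 by-product (k3 = 7.5 M⁻² s⁻¹)

the same everywhere: starting material 0.20 M; time 1.0 min
- zeta: reagent 2.40 M
- alpha: reagent 0.600 M
- gamma: reagent 1.20 M

- part of the starting material that has reacted at the end, zeta
- part of the starting material that has reacted at the end, alpha
- part of the starting material that has reacted at the end, gamma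
- what raising the concentration of reagent from its lowest to its highest value here does to the part of the starting material that has reacted (changes below 5 percentage points count as none) (it falls / it rises / no change)

- by-product is meant together with its idle adduct
- what has gone from starting material into another species counts as reacted, even if it can come back
- run time (zeta): 1.0 min

Take alpha. Call k and c the constants of the plain and the by-product-assisted route, and K the binding constant.

In one extreme all by-product is bound and the assisted route stands idle. Each plain turnover then removes two starting material, one converted and one bound, so the part reacted is 31.2%.

In the other extreme nothing is bound. By-product then multiplies on a time of 1.11 s, far shorter than the 1.0 min run, and in this extreme alpha finishes early.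

Binding is tight, since K times the starting material charged is 70, so alpha lies towards the first extreme. But the balance leaves by-product free, so the assisted route runs. With x = [target] and s the charge of starting material, [idle adduct] ≈ x and [starting material] ≈ s − 2x, while the binding balance gives:

[starting material][by-product] = [idle adduct]/K ≈ x/K

The rate is therefore linear in x:

dx/dt = [reagent](k(s − 2x) + cx/K)

We hold [reagent] at its charge (pseudo-first-order) and set g = c/K − 2k = 0.0110 M⁻¹ s⁻¹. The part reacted, f = 2x/s, is then:

f = (2k/g)(exp(g[reagent]t) − 1)

The charge s has cancelled. Setting f = 1 gives:

D = ln(c/(2Kk))/g = 1.09 M·min

This D is the turnover dose, the product of reagent concentration and time at which, in this reckoning, binding and conversion have together taken up the charge.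

Alpha's dose of 0.600 M·min lies below D, and f = 46.0%, with reagent held at its charge. Gamma at 1.20 M·min and zeta at 2.40 M·min lie past D, so we expect both near completion and a rising trend.

The forecast put zeta at 99.8%, alpha at 43% and gamma at 94%, and of the part reacted it said it rises: “Conversion rises with reagent concentration.”

The simulation gives 99.8% for zeta, 43.2% for alpha and 94.1% for gamma. Of the part reacted, from the lowest reagent to the highest, it rises, by 57 percentage points. Alpha stands 2.8 points below our f, with reagent at 93% of its charge at the end. A neighbour of alpha with 0.24 M of reagent has a dose of 0.240 M·min, further below D, and f gives 16.2%. That neighbour ended with 15.5% reacted, 84.5% of the starting material still free and 7.82% as target.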